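# Proposed synthesis of CNP0174688.1, epimesquitol-(4β→6)-epioritin-4α-ol (16)

## Analysis of the target

Target 16 is a B-type proanthocyanidin dimer. An upper flavan unit (benzo ring A with 7,8-OH, 3,4-dihydroxyphenyl ring B, pyran ring C) is joined through C4 of ring C to C6 of the benzo ring D of a lower flavan-3,4-diol unit (4-hydroxyphenyl ring E, pyran ring F). Ring C is 2R,3R,4S: 2-aryl α, 3-OH α, 4-aryl β, i.e. 2,3-cis-3,4-trans. Ring F is 2R,3R,4R: 2-aryl, 3-OH and 4-OH all on the α face, i.e. all-cis. The six stereocentres therefore form two contiguous triads that share the 2R,3R cis motif. The trans-selective standard reactions of flavonoid chemistry (hydride reduction of dihydroflavonols, hydroboration or epoxidation of flavenes) place the C3 oxygen anti to the 2-aryl group and give neither triad.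

The feature that invites the chosen move is ring F (O1–C2–C3–C4–C4a–C8a). Its three substituents sit on one face, which is what suprafacial addition of two H2 to a flat 3-hydroxy-4H-chromen-4-one would give. Ring C has the same cis C2/C3 pair, with C4 substituted with inversion relative to such an all-cis diol.

Sensitive groups are the benzylic C4–OH of ring F (ionises in acid, self-condenses, can be hydrogenolysed), the acid-labile C4(C)–C6(D) bond, two pyrogallol-type rings and a catechol (air oxidation, fast in base), and C2 of each unit (epimerisation through quinone methides once the 4'-OH is free). The hard points are regiocontrol of the linkage (C6 against C5 of a weakly nucleophilic pyrogallol-type ring D) while the lower unit is itself a latent C4 electrophile, and two different cis arrays in one molecule.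

## Retrosynthetic reasoning

**16 ⇐ 15.** Only the seven phenolic benzyl ethers are removed in the last step. All aliphatic hydroxyls are already free, so the deprotection is a fast aryl benzyl ether hydrogenolysis.

**15 ⇐ 12 (key disconnection).** The C2–H, C3–H and C4–H bonds of ring F are cut, returning the lower heterocycle to a flat flavonol ring. Precursor 12 has three stereocentres instead of six, has no ionisable benzylic alcohol and is robust to acid, base and oxidants. The forward step must add two H2 to one face of the pyranone, under catalyst control, without touching the upper unit. The cut is made here because it postpones the most labile function of the target to the end and turns three stereocentres into one selectivity problem (face choice).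

**12 ⇐ 9 + 10.** The flavonol ring is opened at O1–C2 and C3–O and at the C2=C3 bond (Claisen–Schmidt condensation, then Algar–Flynn–Oyamada oxidative cyclisation, through chalcone 11). This reduces ring D to an o-hydroxyacetophenone that already carries the upper unit.

**9 ⇐ 8 + 2.** The interflavanyl bond C4(C)–C6(D) is cut between the flavan-4-yl cation derived from 8 and C5 of acetophenone 2. It is cut at this stage and not between two finished flavans because 2 has exactly one activated free position (para to its phenolic OH, not ortho to the acetyl group), which maps onto C6(D). The nucleophile also carries no benzylic alcohol that could ionise. The forward reaction is an SN1 Friedel–Crafts alkylation in which the arene enters anti to the 3-OH, converting the all-cis diol into the 3,4-trans 4-aryl flavan.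

**8 ⇐ 5.** The same dearomative disconnection as for ring F is applied to ring C on the monomer. The catalyst sense can therefore be established on a simple substrate and reused in the key step.

**5 ⇐ 2 + 3, and 2 ⇐ 1.** Flavonol 5 comes from acetophenone 2 and aldehyde 3 through chalcone 4. Acetophenone 2 comes from gallacetophenone 1 by benzylation of the two non-chelated hydroxyls. Compound 2 is thus used twice, as ring A precursor and as ring D nucleophile, and the sequence acetophenone → flavonol → all-cis diol → Friedel–Crafts is iterated.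

## Alternatives that were turned down

**Alternative 1: (textbook) interflavanyl bond last, between two finished flavans.**
- Disconnection: C4(C)–C6(D).
- Forward key step: acid-promoted Friedel–Crafts alkylation of (2R,3R,4R)-7,8-bis(benzyloxy)-2-[4-(benzyloxy)phenyl]chromane-3,4-diol A1 by the cation from 8.
- Turned down because A1 carries the same ionisable benzylic 4-OH as the electrophile, so under the acid it is both donor and acceptor (homo-coupling, C4–O ethers). Ring D of A1 also offers C5 (para to the 8-oxygen) and two alcohol oxygens besides C6. A1 needs its own complete stereocontrolled synthesis, so convergence saves no steps, and the most labile function of the target passes through the least selective step.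

**Alternative 2: dearomatisation of a flavylium ion at C4.**
- Disconnection: the same C4(C)–C(D) bond, at the benzopyrylium oxidation level.
- Forward key step: addition of C5 of 2 to C4 of the 3-hydroxyflavylium salt A2 to give the 4-aryl-4H-chromen-3-ol A3, then hydrogenation of its C2=C3 enol.
- Turned down because A3 forms from two achiral partners and would need a chiral counter-anion to control a remote face. It also tautomerises to the 3-ketone, which makes C2 and C4 epimerisable. Decisively, hydrogen adds to C2=C3 anti to the C4 aryl group, leaving 2-aryl and 3-OH cis to the 4-aryl group (all-cis ring C), while the target needs the 4-aryl group trans to both. Any approach-controlled reduction has the same defect, and repairing C4 by acid equilibration is Alternative 1 with extra steps.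

**Alternative 3: ring C by an o-quinone methide hetero-Diels–Alder reaction.**
- Disconnection: O1–C2 and C3–C4 of ring C, with C4 brought in on ring D.
- Forward key step: dehydration of benzhydrol A4 to the ring-A o-quinone methide and [4+2] cycloaddition with the (Z)-enol ether A5.
- Turned down because the enol ether is polarised so that its aryl-bearing β-carbon bonds to C4, which gives a 2-silyloxy-3-aryl (isoflavan-type) chroman. The 2,3-cis-3,4-trans array would further require a (Z)-dienophile reacting through an exo transition state against the usual endo preference. A4 presupposes the whole lower unit, protected (an acetonide whose removal needs acid) and functionalised at C6, which costs more steps than the cycloaddition saves.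

Key step: step 6

Remarks and assumptions:
- Gallacetophenone 1, aldehydes 3 and 10, benzyl bromide and hexamethyldisilazane are taken as commercial.
- The CIP descriptor of C4 of the upper unit is R in intermediates 9 and 11–15 (ring D bears O-benzyl) and S in the target 16 (ring D bears OH). This is a priority change, not an inversion: the 4-aryl group is β, trans to the 3-OH, throughout.
- The Ru–NHC ligand enantiomer is to be assigned in a pilot run on 5 so that the 2R series results.

## Route

Step 1
Reactants: 1 gallacetophenone (1-(2,3,4-trihydroxyphenyl)ethan-1-one)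
Product: 2 1-[3,4-bis(benzyloxy)-2-hydroxyphenyl]ethan-1-one
Conditions: BnBr (2.05 equiv), K2CO3 (2.2 equiv), acetone, reflux
Reagents that add atoms: benzyl bromide, BrCc1ccccc1
Why: Williamson etherification; the 2-OH is hydrogen-bonded to the acetyl carbonyl and is the least acidic and least nucleophilic hydroxyl, so the 3- and 4-OH should be benzylated selectively.

Step 2
Reactants: 2 1-[3,4-bis(benzyloxy)-2-hydroxyphenyl]ethan-1-one; 3 3,4-bis(benzyloxy)benzaldehyde
Product: 5 7,8-bis(benzyloxy)-2-[3,4-bis(benzyloxy)phenyl]-3-hydroxy-4H-chromen-4-one, via chalcone 4 (not isolated)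
Conditions: KOH, EtOH–THF, rt; then 30% H2O2, aq NaOH, 0 °C → rt
Reagents that add atoms: hydrogen peroxide, OO
Why: Claisen–Schmidt condensation followed in the same flask by the Algar–Flynn–Oyamada reaction; a 2'-hydroxychalcone without a 6'-substituent should cyclise to the flavonol and not to an aurone.

Step 3
Reactants: 5 7,8-bis(benzyloxy)-2-[3,4-bis(benzyloxy)phenyl]-3-hydroxy-4H-chromen-4-one
Product: 8 (2R,3R,4R)-7,8-bis(benzyloxy)-2-[3,4-bis(benzyloxy)phenyl]chromane-3,4-diol, via O-silylated flavonol 6 (not isolated), via O-silylated chromanol 7 (not isolated)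
Conditions: HMDS, cat. saccharin, toluene, 80 °C, evaporate; preformed Ru–NHC catalyst {[Ru(cod)(2-methylallyl)2] 5 mol %, SINpEt·HBF4 10 mol %, KOtBu 0.9 equiv per azolium}, toluene, H2 (100 bar), 40 °C; then K2CO3 (cat.), MeOH, rt
Reagents that add atoms: none
Why: Proposed new method: O-silylation removes the chelating flavonol OH, after which a chiral Ru(II)–NHC hydride should add H2 across C2=C3 from one face and reduce C4=O from the same face (anti to the 2-aryl and 3-OSiMe3 groups), giving the all-cis 2R,3R,4R array under catalyst control. The closest known reaction types are the Ru–NHC asymmetric hydrogenation of flavones and chromones to cis-flavan-4-ols and the heterogeneous hydrogenation of 3-hydroxyflavones to racemic 2,3-cis-3,4-cis diols; the new element is the 3-oxygenated, tetrasubstituted C2=C3 bond.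

Step 4
Reactants: 8 (2R,3R,4R)-7,8-bis(benzyloxy)-2-[3,4-bis(benzyloxy)phenyl]chromane-3,4-diol; 2 1-[3,4-bis(benzyloxy)-2-hydroxyphenyl]ethan-1-one
Product: 9 1-{3,4-bis(benzyloxy)-5-[(2R,3R,4R)-7,8-bis(benzyloxy)-2-[3,4-bis(benzyloxy)phenyl]-3-hydroxychroman-4-yl]-2-hydroxyphenyl}ethan-1-one (4β-aryl, 3,4-trans)
Conditions: 2 (8 equiv), BF3·OEt2 (0.3 equiv), CH2Cl2, −20 → 0 °C, slow addition of 8; excess 2 recovered
Reagents that add atoms: none
Why: Friedel–Crafts alkylation through the flavan-4-yl cation (stabilised by O1 and the 7-oxygen), which a 2,3-cis flavan should accept anti to the pseudo-axial 3-OH (β face), giving the 3,4-trans product with net inversion of the all-cis diol. C5 of 2 is the only ring position para to the phenolic OH and not ortho to the acetyl group, so the later (4→6) linkage is fixed by the substitution pattern.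

Step 5
Reactants: 9 1-{3,4-bis(benzyloxy)-5-[(2R,3R,4R)-7,8-bis(benzyloxy)-2-[3,4-bis(benzyloxy)phenyl]-3-hydroxychroman-4-yl]-2-hydroxyphenyl}ethan-1-one; 10 4-(benzyloxy)benzaldehyde
Product: 12 7,8-bis(benzyloxy)-2-[4-(benzyloxy)phenyl]-3-hydroxy-6-[(2R,3R,4R)-7,8-bis(benzyloxy)-2-[3,4-bis(benzyloxy)phenyl]-3-hydroxychroman-4-yl]-4H-chromen-4-one, via chalcone 11 (not isolated)
Conditions: KOH, EtOH–THF, rt; then 30% H2O2, aq NaOH, 0 °C → rt
Reagents that add atoms: hydrogen peroxide, OO
Why: Second Claisen–Schmidt/Algar–Flynn–Oyamada sequence, on the chelated o-hydroxyacetophenone of ring D. With all phenols of the upper unit benzylated, no quinone methide can form, so C2, C3 and C4 of ring C should be stable to the base.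

Step 6
Reactants: 12 7,8-bis(benzyloxy)-2-[4-(benzyloxy)phenyl]-3-hydroxy-6-[(2R,3R,4R)-7,8-bis(benzyloxy)-2-[3,4-bis(benzyloxy)phenyl]-3-hydroxychroman-4-yl]-4H-chromen-4-one
Product: 15 (2R,3R,4R)-7,8-bis(benzyloxy)-2-[4-(benzyloxy)phenyl]-6-[(2R,3R,4R)-7,8-bis(benzyloxy)-2-[3,4-bis(benzyloxy)phenyl]-3-hydroxychroman-4-yl]chromane-3,4-diol, via bis-O-silylated flavonol 13 (not isolated), via bis-O-silylated chromanol 14 (not isolated)
Conditions: HMDS, cat. saccharin, toluene, 80 °C, evaporate; preformed Ru–NHC catalyst {[Ru(cod)(2-methylallyl)2] 10 mol %, SINpEt·HBF4 20 mol %, KOtBu 0.9 equiv per azolium; same ligand enantiomer as step 3}, toluene, H2 (100 bar), 40 °C; then K2CO3 (cat.), MeOH, rt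
Reagents that add atoms: none
Why: Proposed new method: after O-silylation (which removes the chelating flavonol OH), the chiral Ru(II)–NHC hydride should bind one face of the flat pyranone of ring F and transfer H2 suprafacially to C2=C3, giving the 2,3-cis 3-silyloxyflavanone, whose C4=O is then reduced from the same, now less hindered face (anti to the 2-aryl and 3-OSiMe3 groups). The closest known reaction types are the Ru–NHC-catalysed asymmetric hydrogenation of flavones and chromones to cis-flavan-4-ols and the heterogeneous hydrogenation of 3-hydroxyflavones to racemic 2,3-cis-3,4-cis-flavan-3,4-diols; what is new is the 3-oxygenated, tetrasubstituted C2=C3 bond in a homogeneous, enantioface-selective setting. No ring is closed: ring F is dearomatised and its sp2 atoms C2, C3 and C4 become the three new stereocentres. C2(F) (R) is set by the catalyst's choice of enantioface, C3(F) (R) follows from syn addition across C2=C3, and C4(F) (R) follows from delivery of the third hydride on the same face, reinforced by the substrate because that face is anti to the pseudo-axial 3-oxygen. The step needs chemoselectivity for the pyranone over the benzyl ethers, the benzenoid rings and the benzylic C–O and C–C bonds of the upper unit, which the electron-poor enone character of the chromone and the mild temperature should secure. It also needs face selectivity that is independent of the three existing stereocentres: the upper unit sits on C6(D), in the plane of the chromone and remote from C2–C4, so the catalyst sense established on 5 in step 3 should carry over. The same ligand enantiomer serves both steps because both units require the 2R,3R,4R all-cis sense.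

Step 7
Reactants: 15 (2R,3R,4R)-7,8-bis(benzyloxy)-2-[4-(benzyloxy)phenyl]-6-[(2R,3R,4R)-7,8-bis(benzyloxy)-2-[3,4-bis(benzyloxy)phenyl]-3-hydroxychroman-4-yl]chromane-3,4-diol
Product: 16 (2R,3R,4R)-2-(4-hydroxyphenyl)-6-[(2R,3R,4S)-2-(3,4-dihydroxyphenyl)-3,7,8-trihydroxychroman-4-yl]chromane-3,4,7,8-tetrol (target)
Conditions: H2 (1 atm), Pd(OH)2/C, THF–MeOH, rt, neutral, stopped at full debenzylation; filtration and concentration under argon
Reagents that add atoms: none
Why: Hydrogenolysis of seven aryl benzyl ethers; these cleave much faster than a free secondary benzylic alcohol in a neutral medium, so the C4(F)–OH, the O1–C2 bonds and the interflavanyl bond should survive. No stereocentre is touched.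

## Compound list

1 | gallacetophenone, 1-(2,3,4-trihydroxyphenyl)ethan-1-one | CC(=O)c1ccc(O)c(O)c1O | starting material
2 | 1-[3,4-bis(benzyloxy)-2-hydroxyphenyl]ethan-1-one | CC(=O)c1ccc(OCc2ccccc2)c(OCc2ccccc2)c1O | intermediate
3 | 3,4-bis(benzyloxy)benzaldehyde | O=Cc1ccc(OCc2ccccc2)c(OCc2ccccc2)c1 | starting material
4 | (E)-1-[3,4-bis(benzyloxy)-2-hydroxyphenyl]-3-[3,4-bis(benzyloxy)phenyl]prop-2-en-1-one | O=C(/C=C/c1ccc(OCc2ccccc2)c(OCc2ccccc2)c1)c1ccc(OCc2ccccc2)c(OCc2ccccc2)c1O | intermediate
5 | 7,8-bis(benzyloxy)-2-[3,4-bis(benzyloxy)phenyl]-3-hydroxy-4H-chromen-4-one | O=c1c(O)c(-c2ccc(OCc3ccccc3)c(OCc3ccccc3)c2)oc2c(OCc3ccccc3)c(OCc3ccccc3)ccc12 | intermediate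
6 | 7,8-bis(benzyloxy)-2-[3,4-bis(benzyloxy)phenyl]-3-(trimethylsilyloxy)-4H-chromen-4-one | O=c1c(O[Si](C)(C)C)c(-c2ccc(OCc3ccccc3)c(OCc3ccccc3)c2)oc2c(OCc3ccccc3)c(OCc3ccccc3)ccc12 | intermediate
7 | (2R,3R,4R)-7,8-bis(benzyloxy)-2-[3,4-bis(benzyloxy)phenyl]-3-(trimethylsilyloxy)chroman-4-ol | O(Cc6ccccc6)c1ccc([C@H]2Oc3c(ccc(OCc6ccccc6)c3OCc6ccccc6)[C@@H](O)[C@H]2O[Si](C)(C)C)cc1OCc6ccccc6 | intermediate
8 | (2R,3R,4R)-7,8-bis(benzyloxy)-2-[3,4-bis(benzyloxy)phenyl]chromane-3,4-diol | O(Cc6ccccc6)c1ccc([C@H]2Oc3c(ccc(OCc6ccccc6)c3OCc6ccccc6)[C@@H](O)[C@H]2O)cc1OCc6ccccc6 | intermediate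
9 | 1-{3,4-bis(benzyloxy)-5-[(2R,3R,4R)-7,8-bis(benzyloxy)-2-[3,4-bis(benzyloxy)phenyl]-3-hydroxychroman-4-yl]-2-hydroxyphenyl}ethan-1-one | CC(=O)c1cc([C@H]4c5ccc(OCc6ccccc6)c(OCc6ccccc6)c5O[C@H](c5ccc(OCc6ccccc6)c(OCc6ccccc6)c5)[C@@H]4O)c(OCc6ccccc6)c(OCc6ccccc6)c1O | intermediate
10 | 4-(benzyloxy)benzaldehyde | O=Cc1ccc(OCc2ccccc2)cc1 | starting material
11 | (E)-1-{3,4-bis(benzyloxy)-5-[(2R,3R,4R)-7,8-bis(benzyloxy)-2-[3,4-bis(benzyloxy)phenyl]-3-hydroxychroman-4-yl]-2-hydroxyphenyl}-3-[4-(benzyloxy)phenyl]prop-2-en-1-one | O=C(/C=C/c2ccc(OCc6ccccc6)cc2)c1cc([C@H]4c5ccc(OCc6ccccc6)c(OCc6ccccc6)c5O[C@H](c5ccc(OCc6ccccc6)c(OCc6ccccc6)c5)[C@@H]4O)c(OCc6ccccc6)c(OCc6ccccc6)c1O | intermediate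
12 | 7,8-bis(benzyloxy)-2-[4-(benzyloxy)phenyl]-3-hydroxy-6-[(2R,3R,4R)-7,8-bis(benzyloxy)-2-[3,4-bis(benzyloxy)phenyl]-3-hydroxychroman-4-yl]-4H-chromen-4-one | O=c1c(O)c(-c2ccc(OCc6ccccc6)cc2)oc2c(OCc6ccccc6)c(OCc6ccccc6)c(cc12)[C@H]4c5ccc(OCc6ccccc6)c(OCc6ccccc6)c5O[C@H](c5ccc(OCc6ccccc6)c(OCc6ccccc6)c5)[C@@H]4O | intermediate
13 | bis(trimethylsilyl) ether of 12 (flavonol 3-O and upper-unit 3-O) | O=c1c(O[Si](C)(C)C)c(-c2ccc(OCc6ccccc6)cc2)oc2c(OCc6ccccc6)c(OCc6ccccc6)c(cc12)[C@H]4c5ccc(OCc6ccccc6)c(OCc6ccccc6)c5O[C@H](c5ccc(OCc6ccccc6)c(OCc6ccccc6)c5)[C@@H]4O[Si](C)(C)C | intermediate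
14 | (2R,3R,4R)-7,8-bis(benzyloxy)-2-[4-(benzyloxy)phenyl]-3-(trimethylsilyloxy)-6-[(2R,3R,4R)-7,8-bis(benzyloxy)-2-[3,4-bis(benzyloxy)phenyl]-3-(trimethylsilyloxy)chroman-4-yl]chroman-4-ol | O(Cc6ccccc6)c1ccc([C@H]2Oc3c(cc([C@H]4c5ccc(OCc6ccccc6)c(OCc6ccccc6)c5O[C@H](c5ccc(OCc6ccccc6)c(OCc6ccccc6)c5)[C@@H]4O[Si](C)(C)C)c(OCc6ccccc6)c3OCc6ccccc6)[C@@H](O)[C@H]2O[Si](C)(C)C)cc1 | intermediate
15 | (2R,3R,4R)-7,8-bis(benzyloxy)-2-[4-(benzyloxy)phenyl]-6-[(2R,3R,4R)-7,8-bis(benzyloxy)-2-[3,4-bis(benzyloxy)phenyl]-3-hydroxychroman-4-yl]chromane-3,4-diol | O(Cc6ccccc6)c1ccc([C@H]2Oc3c(cc([C@H]4c5ccc(OCc6ccccc6)c(OCc6ccccc6)c5O[C@H](c5ccc(OCc6ccccc6)c(OCc6ccccc6)c5)[C@@H]4O)c(OCc6ccccc6)c3OCc6ccccc6)[C@@H](O)[C@H]2O)cc1 | intermediate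
16 | (2R,3R,4R)-2-(4-hydroxyphenyl)-6-[(2R,3R,4S)-2-(3,4-dihydroxyphenyl)-3,7,8-trihydroxychroman-4-yl]chromane-3,4,7,8-tetrol | Oc1ccc([C@H]2Oc3c(cc([C@H]4c5ccc(O)c(O)c5O[C@H](c5ccc(O)c(O)c5)[C@@H]4O)c(O)c3O)[C@@H](O)[C@H]2O)cc1 | target

## Step count and least certain steps

Total step count: 7. Longest linear sequence: 7 steps (1 → 16).

**Step 6 (key step, proposed new method).** The hydrogenation may stall at the tetrasubstituted C2=C3 bond (catalyst inhibition if traces of desilylated flavonolate chelate ruthenium). The intermediate 2,3-cis flavanone may epimerise at C3 before the carbonyl is reduced. The face selectivity may be insufficient. The fallback uses known chemistry and gives up catalyst control: it sets out from 12, which is hydrogenated with its 3-OH free over a heterogeneous catalyst (Raney nickel or Adams' catalyst, H2 under pressure, EtOAc–EtOH). This is the classical all-cis reduction of flavonols. It should give 15 together with (2S,3S,4S)-7,8-bis(benzyloxy)-2-[4-(benzyloxy)phenyl]-6-[(2R,3R,4R)-7,8-bis(benzyloxy)-2-[3,4-bis(benzyloxy)phenyl]-3-hydroxychroman-4-yl]chromane-3,4-diol F1. Because the upper unit is enantiopure the two are diastereomers and are separated by chromatography on silica. The route is rejoined at 15.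

**Step 3 (proposed new method).** The same failure processes apply, here on the monomer, where incomplete enantioselection would be carried into every later compound. The fallback sets out from 5 and uses the same classical heterogeneous hydrogenation to give the racemic all-cis diol, i.e. 8 together with (2S,3S,4S)-7,8-bis(benzyloxy)-2-[3,4-bis(benzyloxy)phenyl]chromane-3,4-diol F2. Resolution by preparative chromatography on a chiral stationary phase returns the route to 8.

**Step 4.** Self-alkylation and over-alkylation are the main danger. The acetyl group makes C5 of 2 less nucleophilic than C6 of ring A in 8 and in the product 9, so the cation may be consumed by flavan rings and not by 2 even with excess 2 and slow addition. Reversible O-alkylation is a lesser concern. The fallback changes the partner, not the acid: it sets out from 8 and couples it with a large excess of unprotected gallacetophenone 1 (BF3·OEt2, dioxane–CH2Cl2). Two free hydroxyls ortho and para to C5 and no flanking benzyl group make 1 the better and less hindered nucleophile. This should give 1-{5-[(2R,3R,4S)-7,8-bis(benzyloxy)-2-[3,4-bis(benzyloxy)phenyl]-3-hydroxychroman-4-yl]-2,3,4-trihydroxyphenyl}ethan-1-one F3. Selective benzylation of its two non-chelated phenols (BnBr 2.1 equiv, K2CO3, DMF, rt) returns the route to 9.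

**Step 7.** Hydrogenolytic loss of the benzylic C4(F)–OH may compete with debenzylation, and the free pyrogallol rings may oxidise during isolation. The fallback moves the debenzylation ahead of the dearomatisation, so that no benzylic alcohol is present when palladium is used. It sets out from 12, which is debenzylated (H2, Pd(OH)2/C, THF–MeOH; the flavonol ring is inert under these conditions) to 3,7,8-trihydroxy-2-(4-hydroxyphenyl)-6-[(2R,3R,4S)-2-(3,4-dihydroxyphenyl)-3,7,8-trihydroxychroman-4-yl]-4H-chromen-4-one F4. This is persilylated in the flask (HMDS, cat. saccharin, toluene) to the nonakis(trimethylsilyl) ether of F4 F5. F5 is hydrogenated as in step 6 (or over a heterogeneous catalyst with separation of diastereomers) to the ring-F (2R,3R,4R)-chroman-4-ol nonakis(trimethylsilyl) ether F6. Neutral methanolysis (MeOH, cat. AcOH, rt, argon) then gives 16 directly.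

## Further compounds

F1 | step 6 | (2S,3S,4S)-7,8-bis(benzyloxy)-2-[4-(benzyloxy)phenyl]-6-[(2R,3R,4R)-7,8-bis(benzyloxy)-2-[3,4-bis(benzyloxy)phenyl]-3-hydroxychroman-4-yl]chromane-3,4-diol | O(Cc6ccccc6)c1ccc([C@@H]2Oc3c(cc([C@H]4c5ccc(OCc6ccccc6)c(OCc6ccccc6)c5O[C@H](c5ccc(OCc6ccccc6)c(OCc6ccccc6)c5)[C@@H]4O)c(OCc6ccccc6)c3OCc6ccccc6)[C@H](O)[C@@H]2O)cc1
F2 | step 3 | (2S,3S,4S)-7,8-bis(benzyloxy)-2-[3,4-bis(benzyloxy)phenyl]chromane-3,4-diol | O(Cc6ccccc6)c1ccc([C@@H]2Oc3c(ccc(OCc6ccccc6)c3OCc6ccccc6)[C@H](O)[C@@H]2O)cc1OCc6ccccc6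
F3 | step 4 | 1-{5-[(2R,3R,4S)-7,8-bis(benzyloxy)-2-[3,4-bis(benzyloxy)phenyl]-3-hydroxychroman-4-yl]-2,3,4-trihydroxyphenyl}ethan-1-one | CC(=O)c1cc([C@H]4c5ccc(OCc6ccccc6)c(OCc6ccccc6)c5O[C@H](c5ccc(OCc6ccccc6)c(OCc6ccccc6)c5)[C@@H]4O)c(O)c(O)c1O
F4 | step 7 | 3,7,8-trihydroxy-2-(4-hydroxyphenyl)-6-[(2R,3R,4S)-2-(3,4-dihydroxyphenyl)-3,7,8-trihydroxychroman-4-yl]-4H-chromen-4-one | O=c1c(O)c(-c2ccc(O)cc2)oc2c(O)c(O)c(cc12)[C@H]4c5ccc(O)c(O)c5O[C@H](c5ccc(O)c(O)c5)[C@@H]4O
F5 | step 7 | nonakis(trimethylsilyl) ether of F4 (upper-unit C4 is R by CIP) | O=c1c(O[Si](C)(C)C)c(-c2ccc(O[Si](C)(C)C)cc2)oc2c(O[Si](C)(C)C)c(O[Si](C)(C)C)c(cc12)[C@H]4c5ccc(O[Si](C)(C)C)c(O[Si](C)(C)C)c5O[C@H](c5ccc(O[Si](C)(C)C)c(O[Si](C)(C)C)c5)[C@@H]4O[Si](C)(C)C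
F6 | step 7 | (2R,3R,4R)-3,7,8-tris(trimethylsilyloxy)-2-[4-(trimethylsilyloxy)phenyl]-6-[(2R,3R,4R)-3,7,8-tris(trimethylsilyloxy)-2-[3,4-bis(trimethylsilyloxy)phenyl]chroman-4-yl]chroman-4-ol | C[Si](C)(C)Oc1ccc([C@H]2Oc3c(cc([C@H]4c5ccc(O[Si](C)(C)C)c(O[Si](C)(C)C)c5O[C@H](c5ccc(O[Si](C)(C)C)c(O[Si](C)(C)C)c5)[C@@H]4O[Si](C)(C)C)c(O[Si](C)(C)C)c3O[Si](C)(C)C)[C@@H](O)[C@H]2O[Si](C)(C)C)cc1
A1 | alternative 1 | (2R,3R,4R)-7,8-bis(benzyloxy)-2-[4-(benzyloxy)phenyl]chromane-3,4-diol | O(Cc6ccccc6)c1ccc([C@H]2Oc3c(ccc(OCc6ccccc6)c3OCc6ccccc6)[C@@H](O)[C@H]2O)cc1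
A2 | alternative 2 | 7,8-bis(benzyloxy)-2-[3,4-bis(benzyloxy)phenyl]-3-hydroxychromenylium chloride | Oc1cc2ccc(OCc6ccccc6)c(OCc6ccccc6)c2[o+]c1-c1ccc(OCc6ccccc6)c(OCc6ccccc6)c1.[Cl-]
A3 | alternative 2 | 1-{3,4-bis(benzyloxy)-5-[7,8-bis(benzyloxy)-2-[3,4-bis(benzyloxy)phenyl]-3-hydroxy-4H-chromen-4-yl]-2-hydroxyphenyl}ethan-1-one (racemic at C4) | CC(=O)c1cc(C2c3ccc(OCc6ccccc6)c(OCc6ccccc6)c3OC(c3ccc(OCc6ccccc6)c(OCc6ccccc6)c3)=C2O)c(OCc6ccccc6)c(OCc6ccccc6)c1O
A4 | alternative 3 | [3,4-bis(benzyloxy)-2-hydroxyphenyl][(2R,3S,4R)-7,8-bis(benzyloxy)-2-[4-(benzyloxy)phenyl]-3,4-(isopropylidenedioxy)chroman-6-yl]methanol (carbinol centre undefined) | O(Cc6ccccc6)c1ccc([C@H]2Oc3c(cc(C(O)c8ccc(OCc6ccccc6)c(OCc6ccccc6)c8O)c(OCc6ccccc6)c3OCc6ccccc6)[C@@H](OC(C)(C)O7)[C@H]27)cc1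
A5 | alternative 3 | (Z)-[2-[3,4-bis(benzyloxy)phenyl]ethenyloxy]tri(propan-2-yl)silane | CC(C)[Si](O/C=C\c1ccc(OCc6ccccc6)c(OCc6ccccc6)c1)(C(C)C)C(C)C
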